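**Retrosynthetic overview**
- The (E)-CH=CH-CH2OH arm on ring B (the syringyl ring) is cut back to an aryl aldehyde: Wittig C2 extension, then one hydride reduction that also frees the ring A (guaiacyl) phenol.
- C9-OH is cut back to a vinyl group (ozonolysis, borohydride).
- Key disconnection C7–C8: an oxygen-bearing (Z)-aryloxyallyl anion, carried on a chiral borane, adds to a vanillin ester, so two carbons that are both natural acceptors are joined and both stereocentres are set in that one step.
- Fragments: syringaldehyde (O-allylated, aldehyde masked) and vanillin isobutyrate.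
- No ring is formed: both benzene rings are bought; the only ring made is a temporary 1,3-dioxolane (closed in step 2, opened in step 4).

Assumption: the SMILES is read as the threo (7S,8S) isomer (C7 = benzylic carbinol, C8 = aryloxy carbon, C9 = CH2OH); vanillin isobutyrate (a bulk flavour chemical) and (+)-Ipc2BOMe (Ipc = isopinocampheyl, here from (−)-α-pinene) are taken as catalogue items.

**Step 1**
Reactants: 1 syringaldehyde
Product: 2 4-(allyloxy)-3,5-dimethoxybenzaldehyde
Conditions: allyl bromide (1.2 equiv), K2CO3 (1.5 equiv), DMF, 60 °C, 3 h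
Reagents that add atoms: allyl bromide, C=CCBr
Why: Williamson ether synthesis (SN2 O-alkylation) of the acidic para-formyl phenoxide with a primary allylic bromide; no stereocentre is formed.

**Step 2**
Reactants: 2 4-(allyloxy)-3,5-dimethoxybenzaldehyde
Product: 3 2-[4-(allyloxy)-3,5-dimethoxyphenyl]-1,3-dioxolane
Conditions: ethylene glycol (3 equiv), p-TsOH·H2O (2 mol%), toluene, reflux, Dean–Stark
Reagents that add atoms: ethylene glycol, OCCO
Why: acid-catalysed acetalisation with azeotropic water removal masks the aldehyde against sec-BuLi and the allylborane of step 3, and the allyl aryl ether is stable at 110 °C because both ortho positions are blocked and Claisen rearrangement needs far higher temperature; no stereocentre is formed.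

**Step 3**
Reactants: 3 2-[4-(allyloxy)-3,5-dimethoxyphenyl]-1,3-dioxolane; 4 vanillin isobutyrate (4-formyl-2-methoxyphenyl 2-methylpropanoate)
Product: 9 4-[(1S,2S)-2-[4-(1,3-dioxolan-2-yl)-2,6-dimethoxyphenoxy]-1-hydroxybut-3-en-1-yl]-2-methoxyphenyl 2-methylpropanoate, via lithiated allyl ether 5 (not isolated), via ate complex 6 (not isolated), via (Z)-aryloxyallylborane 7 (not isolated), via borinate ester 8 (not isolated)
Conditions: 3 (1.2 equiv), sec-BuLi (1.15 equiv), THF, −78 °C, 30 min; (+)-Ipc2BOMe (1.2 equiv), −78 °C, 1 h; BF3·OEt2 (1.2 equiv), −78 °C; 4 (1.0 equiv), −78 °C, 4 h; then HOCH2CH2NH2, Et2O, 0 °C, filter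
Reagents that add atoms: none
Why: Proposed new method: the closest known reaction type is the Brown asymmetric γ-alkoxyallylboration of aldehydes, here stretched to an allyl aryl ether carrying the whole ring B unit; sec-BuLi removes the allylic α-oxy proton to give the O-chelated (Z)-oxyallyl anion 5 (an oxygen-bearing carbanion, so C8 reacts with reversed polarity), boron is taken up at the CH2 terminus, BF3 strips methoxide from 6 to free the (Z)-borane 7, and its chair Zimmerman–Traxler transition state with 4 forms the C7–C8 bond syn (threo) while the Ipc groups from (−)-α-pinene direct the allyl unit to the Re face of the aldehyde, which sets 7S and 8S together.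

**Step 4**
Reactants: 9 4-[(1S,2S)-2-[4-(1,3-dioxolan-2-yl)-2,6-dimethoxyphenoxy]-1-hydroxybut-3-en-1-yl]-2-methoxyphenyl 2-methylpropanoate
Product: 12 4-[(1S,2S)-2-(4-formyl-2,6-dimethoxyphenoxy)-1,3-dihydroxypropyl]-2-methoxyphenyl 2-methylpropanoate, via ozonide 10 (not isolated), via diol acetal 11 (not isolated)
Conditions: O3, CH2Cl2, −78 °C (Sudan Red 7B end point); NaBH4 (4 equiv), MeOH, −78 → 0 °C; then 1 M HCl, THF, 20 °C, 1 h
Reagents that add atoms: ozone, [O-][O+]=O; water, O
Why: ozonolysis with reductive work-up cleaves the only alkene much faster than ozone attacks the acylated ring A or the trialkoxy ring B, NaBH4 reduces the ozonide straight to the C9 alcohol so the epimerisable α-aryloxy aldehyde never accumulates, and dilute acid then hydrolyses the electron-rich aryl dioxolane (acetal hydrolysis) without disturbing C7 or C8.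

**Step 5**
Reactants: 12 4-[(1S,2S)-2-(4-formyl-2,6-dimethoxyphenoxy)-1,3-dihydroxypropyl]-2-methoxyphenyl 2-methylpropanoate
Product: 13 ethyl (E)-3-[4-[[(1S,2S)-1,3-dihydroxy-1-[3-methoxy-4-(2-methylpropanoyloxy)phenyl]propan-2-yl]oxy]-3,5-dimethoxyphenyl]prop-2-enoate
Conditions: Ph3P=CHCO2Et (1.3 equiv), toluene, 60 °C
Reagents that add atoms: ethyl (triphenylphosphoranylidene)acetate, CCOC(=O)C=P(c1ccccc1)(c1ccccc1)c1ccccc1
Why: Wittig olefination with a stabilised ylide gives the (E)-cinnamate (typically above 95:5) and tolerates the free diol and the aryl ester; C7 and C8 are not touched.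

**Step 6**
Reactants: 13 ethyl (E)-3-[4-[[(1S,2S)-1,3-dihydroxy-1-[3-methoxy-4-(2-methylpropanoyloxy)phenyl]propan-2-yl]oxy]-3,5-dimethoxyphenyl]prop-2-enoate
Product: 14 (1S,2S)-1-(4-hydroxy-3-methoxyphenyl)-2-[4-[(E)-3-hydroxyprop-1-enyl]-2,6-dimethoxyphenoxy]propane-1,3-diol
Conditions: i-Bu2AlH (8 equiv), CH2Cl2/THF, −78 → 0 °C; aqueous KNaC4H4O6 (potassium sodium tartrate) work-up
Reagents that add atoms: none
Why: i-Bu2AlH reduces the conjugated ethyl ester by 1,2-addition only to the (E)-allylic alcohol and cleaves the aryl isobutyrate in the same flask (ester reduction), and the neutral tartrate work-up avoids quinone-methide-type epimerisation at C7.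

**Compound list**
1 | syringaldehyde (4-hydroxy-3,5-dimethoxybenzaldehyde) | COc1cc(C=O)cc(OC)c1O | starting material
2 | 4-(allyloxy)-3,5-dimethoxybenzaldehyde | C=CCOc1c(OC)cc(C=O)cc1OC | intermediate
3 | 2-[4-(allyloxy)-3,5-dimethoxyphenyl]-1,3-dioxolane | C=CCOc1c(OC)cc(C2OCCO2)cc1OC | intermediate
4 | vanillin isobutyrate (4-formyl-2-methoxyphenyl 2-methylpropanoate) | COc1cc(C=O)ccc1OC(=O)C(C)C | starting material
5 | [(Z)-3-[4-(1,3-dioxolan-2-yl)-2,6-dimethoxyphenoxy]prop-2-en-1-yl]lithium (O-chelated oxyallyl anion) | [Li]C/C=C\Oc1c(OC)cc(C2OCCO2)cc1OC | intermediate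
6 | lithium [(Z)-3-[4-(1,3-dioxolan-2-yl)-2,6-dimethoxyphenoxy]allyl]bis(isopinocampheyl)(methoxy)borate | [Li+].CO[B-](C/C=C\Oc1c(OC)cc(C2OCCO2)cc1OC)([C@H]1C[C@H]2C[C@@H]([C@@H]1C)C2(C)C)[C@H]1C[C@H]2C[C@@H]([C@@H]1C)C2(C)C | intermediate
7 | [(Z)-3-[4-(1,3-dioxolan-2-yl)-2,6-dimethoxyphenoxy]allyl]bis(isopinocampheyl)borane | COc1cc(C2OCCO2)cc(OC)c1O/C=C\CB([C@H]1C[C@H]2C[C@@H]([C@@H]1C)C2(C)C)[C@H]1C[C@H]2C[C@@H]([C@@H]1C)C2(C)C | intermediate
8 | O-bis(isopinocampheyl)boryl ether of 9 at the C7 oxygen (7S,8S) | COc1cc([C@H](OB([C@H]4C[C@H]5C[C@@H]([C@@H]4C)C5(C)C)[C@H]4C[C@H]5C[C@@H]([C@@H]4C)C5(C)C)[C@H](C=C)Oc2c(OC)cc(C3OCCO3)cc2OC)ccc1OC(=O)C(C)C | intermediate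
9 | 4-[(1S,2S)-2-[4-(1,3-dioxolan-2-yl)-2,6-dimethoxyphenoxy]-1-hydroxybut-3-en-1-yl]-2-methoxyphenyl 2-methylpropanoate | COc1cc([C@H](O)[C@H](C=C)Oc2c(OC)cc(C3OCCO3)cc2OC)ccc1OC(=O)C(C)C | intermediate
10 | secondary ozonide of 9 (vinyl group turned into a 1,2,4-trioxolan-3-yl group; C7 and C8 arranged as in 9; trioxolane carbon a mixture) | COc1cc([C@H](O)[C@H](C3OCOO3)Oc2c(OC)cc(C4OCCO4)cc2OC)ccc1OC(=O)C(C)C | intermediate
11 | 4-[(1S,2S)-2-[4-(1,3-dioxolan-2-yl)-2,6-dimethoxyphenoxy]-1,3-dihydroxypropyl]-2-methoxyphenyl 2-methylpropanoate | COc1cc([C@H](O)[C@H](CO)Oc2c(OC)cc(C3OCCO3)cc2OC)ccc1OC(=O)C(C)C | intermediate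
12 | 4-[(1S,2S)-2-(4-formyl-2,6-dimethoxyphenoxy)-1,3-dihydroxypropyl]-2-methoxyphenyl 2-methylpropanoate | COc1cc([C@H](O)[C@H](CO)Oc2c(OC)cc(C=O)cc2OC)ccc1OC(=O)C(C)C | intermediate
13 | ethyl (E)-3-[4-[[(1S,2S)-1,3-dihydroxy-1-[3-methoxy-4-(2-methylpropanoyloxy)phenyl]propan-2-yl]oxy]-3,5-dimethoxyphenyl]prop-2-enoate | COc1cc([C@H](O)[C@H](CO)Oc2c(OC)cc(/C=C/C(=O)OCC)cc2OC)ccc1OC(=O)C(C)C | intermediate
14 | (1S,2S)-1-(4-hydroxy-3-methoxyphenyl)-2-[4-[(E)-3-hydroxyprop-1-enyl]-2,6-dimethoxyphenoxy]propane-1,3-diol (threo-guaiacylglycerol 8-O-4′ sinapyl alcohol ether) | COc1cc([C@H](O)[C@H](CO)Oc2c(OC)cc(/C=C/CO)cc2OC)ccc1O | target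

**Step count**
Total: 6 steps. Longest linear sequence: 6 steps (1 → 2 → 3 → 9 → 12 → 13 → 14); 4 enters as purchased in step 3.

**Steps most likely to fail, with fallbacks**

Step 3 (key coupling). Risks:
- ortho-lithiation or acetal attack competing with allylic deprotonation;
- BF3 opening the dioxolane;
- slow or poorly face-selective transfer of the bulky aryloxyallyl group from the Ipc2B reagent;
- ester loss on work-up.

An ee near 90% is expected from the alkoxy precedent, so 12 or 13 would be recrystallised to reach a single enantiomer. The fallback sets out from 3 (and 4) and comes back at 9. The anion 5 is quenched with 2-isopropoxy-4,4,5,5-tetramethyl-1,3,2-dioxaborolane and a mild acidic work-up gives the isolable pinacol (Z)-γ-aryloxyallylboronate F1, so neither BF3 nor a stoichiometric chiral borane is needed. F1 is then added to 4 under chiral Brønsted acid catalysis (5 mol% (R)-3,3′-bis(2,4,6-triisopropylphenyl)-1,1′-binaphthyl-2,2′-diyl hydrogen phosphate, toluene, −30 °C). The enantiomer of the acid is chosen by analogy with allyl- and crotylboronate additions to aryl aldehydes, and the closed chair transition state still gives syn. This forms the pinacol borate ester F2, which aqueous NaHCO3 hydrolyses to 9.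

Step 4 (ozonolysis, reduction, acetal hydrolysis). Risks: ozone attack on the electron-rich ring B, or partial loss of the aryl ester in borohydride/methanol. The fallback sets out from 9 and comes back at 11, which is hydrolysed to 12 exactly as in step 4. The cleavage is done stepwise with an alkene-selective oxidant: OsO4 (2 mol%) with N-methylmorpholine N-oxide in acetone/water gives the triol F3 (isolated; the new carbinol configuration is irrelevant). NaIO4 in THF/pH 7 buffer at 0 °C cleaves only its terminal 1,2-diol to the α-aryloxy aldehyde F4, which is reduced at once with NaBH4 to 11 before it can epimerise.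

Step 6 (global i-Bu2AlH reduction). Risks: insoluble aluminium chelates of the diol-phenol, incomplete ester cleavage, or loss of the acid- and base-sensitive product on work-up. The fallback sets out from 12 and comes back at 14, avoiding aluminium hydride altogether. Wittig reaction of 12 with Ph3P=CHCHO (toluene, 80 °C) gives the (E)-cinnamaldehyde F5. Luche reduction (NaBH4, CeCl3·7H2O, MeOH, −40 °C) gives the allylic alcohol isobutyrate F6. Brief methanolysis (K2CO3, MeOH, 0 °C) removes the isobutyrate to give 14.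

**Further compounds**
F1 | step 3 | 2-[(Z)-3-[4-(1,3-dioxolan-2-yl)-2,6-dimethoxyphenoxy]allyl]-4,4,5,5-tetramethyl-1,3,2-dioxaborolane | COc1cc(C2OCCO2)cc(OC)c1O/C=C\CB1OC(C)(C)C(C)(C)O1
F2 | step 3 | pinacol borate ester of 9 at the C7 oxygen (7S,8S) | COc1cc([C@H](OB3OC(C)(C)C(C)(C)O3)[C@H](C=C)Oc2c(OC)cc(C4OCCO4)cc2OC)ccc1OC(=O)C(C)C
F3 | step 4 | triol from dihydroxylation of the vinyl group of 9 (C7 and C8 as in 9; new carbinol a mixture) | COc1cc([C@H](O)[C@H](C(O)CO)Oc2c(OC)cc(C3OCCO3)cc2OC)ccc1OC(=O)C(C)C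
F4 | step 4 | C9 aldehyde: 4-[2-[4-(1,3-dioxolan-2-yl)-2,6-dimethoxyphenoxy]-1-hydroxy-3-oxopropyl]-2-methoxyphenyl 2-methylpropanoate (C7 and C8 arranged as in 9) | COc1cc([C@H](O)[C@H](C=O)Oc2c(OC)cc(C3OCCO3)cc2OC)ccc1OC(=O)C(C)C
F5 | step 6 | 4-[(1S,2S)-2-[2,6-dimethoxy-4-[(E)-3-oxoprop-1-enyl]phenoxy]-1,3-dihydroxypropyl]-2-methoxyphenyl 2-methylpropanoate | COc1cc([C@H](O)[C@H](CO)Oc2c(OC)cc(/C=C/C=O)cc2OC)ccc1OC(=O)C(C)C
F6 | step 6 | 4-[(1S,2S)-1,3-dihydroxy-2-[4-[(E)-3-hydroxyprop-1-enyl]-2,6-dimethoxyphenoxy]propyl]-2-methoxyphenyl 2-methylpropanoate | COc1cc([C@H](O)[C@H](CO)Oc2c(OC)cc(/C=C/CO)cc2OC)ccc1OC(=O)C(C)C
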